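Begin from how slowly target appears: the winter run reaches 8.8% after 8.00 min, and the autumn run 3.2% after 15.0 min.

| setting | autumn | winter | Monday's | Wednesday's |
|---|---|---|---|---|
| starting material | 0.068 M (in portions, 4) | 0.068 M (in portions, 4) | 0.068 M | 0.068 M (in portions, 4) |
| reagent | 0.19 M | 0.30 M | 0.136 M | 0.136 M |
| temperature | 18 °C | 34 °C | 10 °C | 40 °C |
| remark | run made earlier; portions every 1.5 min | run made earlier; portions every 1.5 min | everything together at the start | the portions of starting material follow each other after 1.5 min, the first at the start |
| time |  |  | 1.5 min | 6.0 min |

| autumn: time / min | autumn: target / % | winter: time / min | winter: target / % |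
|---|---|---|---|
| 2.50 | 0 | 0.500 | 0.3 |
| 8.00 | 1.2 | 1.33 | 0.9 |
| 15.0 | 3.2 | 3.00 | 2.0 |
| 25.0 | 4.1 | 8.00 | 8.8 |

(standard deviation of a reading: 0.5 percentage points)

- which one finishes higher in amount of target, in percent of the starting material charged ("neither" within 2 percentage points) (Monday's / Wednesday's / neither)
- amount of target at the end, in percent of the starting material charged, Monday's
- amount of target at the end, in percent of the starting material charged, Wednesday's

- a reading or a percentage of target counts all its forms, free or not

Compare two times, the time a flask is given and the time it would need to turn its whole charge into target at the mean pace read from a run. Call the second the making time. Divide the time of a reading by the fraction reached: winter gives 90.9 min and autumn 469 min. At a steady pace, and while the fraction stays small, time given over making time estimates the fraction made.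

Set the reagent aside, as my own choice, although winter held 0.30 M against autumn's 0.19 M. Let the whole change in making time belong to temperature, and carry it on as a constant factor per degree. At Wednesday's temperature, the making time is 49.1 min, and at Monday's it is 1060 min. The ratios are then 12.2% for Wednesday's and 0.141% for Monday's, so expect Wednesday's to lead. Read Monday's ratio as the high side: autumn showed 0% at 2.50 min.

The forecast names Wednesday's, with 0.1% (0% to 0.4%) for Monday's and 4.4% (2.3% to 7%) for Wednesday's, noting “The reagent order is untested”. My Wednesday's ratio stands above that range.

The flask gives 0.0194% for Monday's and 13.5% for Wednesday's, so Wednesday's finishes higher.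

    intermediate C → side product (k = 0.00180 s⁻¹, Ea = 92.0 kJ mol⁻¹)
    reagent + intermediate B → target (k = 0.0800 M⁻¹ s⁻¹, Ea = 69.0 kJ mol⁻¹)
    starting material → intermediate B (k = 0.00340 s⁻¹, Ea = 91.0 kJ mol⁻¹)
    crystals ⇌ target, rate k4*(cs4 - [target]) while solid is left; crystals form when [target] > cs4 (solubility = 8.50 mM, k = 0.0660 s⁻¹)
    reagent + intermediate A ⇌ intermediate C (K = 140 M⁻¹, k = 0.0780 M⁻¹ s⁻¹, Ea = 57.0 kJ mol⁻¹, ΔH = −63.0 kJ mol⁻¹)
    starting material + reagent → intermediate A (k = 0.0920 M⁻¹ s⁻¹, Ea = 45.0 kJ mol⁻¹)
    (constants at 40 °C)

Take the difference in temperature away from Monday's flask, keeping its time and its single charge, and it reaches 5.75%. The difference in time is not the reason: with that difference taken away instead, Monday's flask reaches 0.218%. Warmth is a part of the gap, and the warmed flask stays below Wednesday's 13.5%. Wednesday's making time of 49.1 min gave a ratio of 12.2% for that flask, which reached 13.5%. Left for 60.0 min, Wednesday's flask has a ratio of 122%, far past small fractions, and it stands at 30.2%.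

(The earlier runs and the new flask come from a simulation with constants of no real substance; the scatter is artificial.)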